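Siphulin is disconnected at the C4a–C5 bond of ring A. The precursor 17 is a 4-pyrone, the future ring B, that carries ring C (as its tribenzyl derivative) on the C2 methylene and a 2,4-dioxoundecyl chain at C8a. Mild base folds this chain in one operation: C4a of the pyrone adds to the heptyl ketone C5 and loss of water aromatises ring A, leaving oxygen at C7 and C8a and the heptyl group at C5. The pyrone is assembled under neutral conditions from an acylketene and an enol ether in which the diketone is masked as an isoxazoline, so the acidic ring C methylene never meets strong base. One hydrogenolysis then frees siphulin.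

Key step: step 10

Remark: chromone numbering of the target is used for the matching carbons of earlier compounds; the stereocentres of 11, 12, 14, 15, 16 and 18 are formed without control, carried as racemates or diastereomer mixtures, and all erased by step 10.

Step 1
Reactants: 1 orsellinic acid (2,4-dihydroxy-6-methylbenzoic acid)
Product: 2 benzyl 2,4-bis(benzyloxy)-6-methylbenzoate
Conditions: BnBr (3.5 equiv), K2CO3, DMF, 23 °C → 60 °C
Reagents that add atoms: benzyl bromide, BrCc1ccccc1
Why: Williamson-type O-alkylation should benzylate the carboxylate first and then both phenols, so the decarboxylation-prone free acid is capped at once.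

Step 2
Reactants: 2 benzyl 2,4-bis(benzyloxy)-6-methylbenzoate
Product: 3 2-[3,5-bis(benzyloxy)-2-(benzyloxycarbonyl)phenyl]acetic acid
Conditions: LiN(i-Pr)2 (1.2 equiv), THF, −78 °C; CO2 (g); aq. HCl
Reagents that add atoms: carbon dioxide, O=C=O
Why: Ester-directed lateral lithiation of the ortho-toluate gives the benzylic anion, which CO2 should carboxylate at −78 °C faster than it can attack a second hindered ester.

Step 3
Reactants: 3 2-[3,5-bis(benzyloxy)-2-(benzyloxycarbonyl)phenyl]acetic acid; 4 Meldrum's acid (2,2-dimethyl-1,3-dioxane-4,6-dione)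
Product: 5 benzyl 2,4-bis(benzyloxy)-6-[2-(2,2-dimethyl-4,6-dioxo-1,3-dioxan-5-ylidene)-2-hydroxyethyl]benzoate
Conditions: DCC, DMAP, CH2Cl2, 0 °C → 23 °C
Reagents that add atoms: none
Why: Carbodiimide activation with DMAP-mediated C-acylation of Meldrum's acid is routine for arylacetic acids and uses no base able to touch the ring C methylene or the hindered benzyl ester.

Step 4
Reactants: 6 octanal
Product: 7 octanal oxime (E/Z mixture)
Conditions: NH2OH·HCl, NaOAc, EtOH–H2O, 23 °C
Reagents that add atoms: hydroxylamine hydrochloride, Cl.NO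
Why: Oxime condensation of an unhindered aliphatic aldehyde should be quantitative in practice, and either oxime isomer serves.

Step 5
Reactants: 7 octanal oxime; 8 methyl but-3-enoate
Product: 11 methyl 2-(3-heptyl-4,5-dihydro-1,2-oxazol-5-yl)acetate (racemic), via N-hydroxyoctanimidoyl chloride 9 (not isolated), via octanenitrile oxide 10 (not isolated)
Conditions: aq. NaOCl, CH2Cl2, 0 °C → 23 °C, 8 in excess
Reagents that add atoms: none
Why: Chlorination and dehydrochlorination of the aldoxime give the nitrile oxide, whose 1,3-dipolar cycloaddition to the monosubstituted alkene should give the 5-substituted isoxazoline regioselectively; the new stereocentre forms as the racemate and is erased in step 9.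

Step 6
Reactants: 11 methyl 2-(3-heptyl-4,5-dihydro-1,2-oxazol-5-yl)acetate
Product: 12 3-heptyl-5-(2-methoxyprop-2-en-1-yl)-4,5-dihydro-1,2-oxazole (racemic)
Conditions: Cp2TiMe2, toluene, 70 °C, dark; filtration through basic alumina
Reagents that add atoms: dimethyltitanocene, C[Ti](C)(C1C=CC=C1)C1C=CC=C1
Why: Petasis methylenation turns the ester carbonyl into the terminal enol ether without base, so the double bond is placed regiospecifically and the isoxazoline cannot open by beta-elimination.

Step 7
Reactants: 5 acyl Meldrum's acid of ring C; 12 isoxazoline enol ether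
Product: 15 benzyl 2,4-bis(benzyloxy)-6-[[6-[(3-heptyl-4,5-dihydro-1,2-oxazol-5-yl)methyl]-4-oxo-4H-pyran-2-yl]methyl]benzoate (racemic), via acylketene 13 (not isolated), via 2-methoxy-2,3-dihydropyran-4-one 14 (not isolated)
Conditions: toluene, 90 °C; then TsOH·H2O, THF, 23 °C → 50 °C
Reagents that add atoms: none
Why: Thermolysis of the acyl Meldrum's acid releases an acylketene that should undergo [4+2] heterocycloaddition with the enol ether (CH2 terminus to the ketene carbon, ketone oxygen to the acetal carbon), and acid-catalysed loss of methanol then gives the 2,6-disubstituted 4-pyrone with both side chains placed unambiguously and without any base.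

Step 8
Reactants: 15 isoxazoline pyrone
Product: 16 benzyl 2,4-bis(benzyloxy)-6-[[6-(2-hydroxy-4-oxoundecyl)-4-oxo-4H-pyran-2-yl]methyl]benzoate (racemic)
Conditions: Mo(CO)6, MeCN–H2O, 80 °C
Reagents that add atoms: water, O
Why: Reductive N–O cleavage of the isoxazoline by Mo(CO)6 and hydrolysis of the resulting beta-hydroxy imine in the wet medium is a standard unmasking of an aldol unit that should leave benzyl groups and the pyrone untouched.

Step 9
Reactants: 16 beta-hydroxy ketone
Product: 17 benzyl 2,4-bis(benzyloxy)-6-[[6-(2,4-dioxoundecyl)-4-oxo-4H-pyran-2-yl]methyl]benzoate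
Conditions: Dess–Martin periodinane, CH2Cl2, 0 °C → 23 °C
Reagents that add atoms: none
Why: Dess–Martin oxidation of a beta-hydroxy ketone to the enolised 1,3-diketone proceeds under neutral conditions and removes the last stereocentre of the chain.

Step 10
Reactants: 17 pyrone diketone
Product: 19 benzyl 2,4-bis(benzyloxy)-6-[(5-heptyl-7-hydroxy-4-oxo-4H-chromen-2-yl)methyl]benzoate, via aldol adduct 18 (not isolated)
Conditions: DBU (2 equiv), THF, 23 °C → 45 °C; then 1 M HCl
Reagents that add atoms: none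
Why: DBU should deprotonate C8 of the enolised diketone to give a vinylogous enolate running through the pyrone to the C4 carbonyl, whose alpha carbon C4a adds to the C5 ketone to give aldol 18, which loses water by E1cB and tautomerises at C7 to the phenol. The closest known reaction type is the base-mediated aldol aromatisation of 2-(2,4-dioxoalkyl)-4-pyrones to 7-hydroxychromones. Ring A closes in a 6-(enolexo)-exo-trig mode onto the intact ring B. No stereocentre survives, since the carbinol centre of 18 is lost on dehydration. The step needs fold selectivity, and the intact pyrone secures it: C2, C4 and C8a are locked in ring B, any other carbon–carbon closure would be four-membered or bridged, and Claisen attack of C3 on the ring C ester would require deprotonation of the much less acidic ring C methylene, which DBU cannot effect. Reversible oxygen additions to the pyrone are drained by the irreversible aromatisation to the phenoxide.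

Step 11
Reactants: 19 benzyl-protected chromone
Product: 20 siphulin
Conditions: H2 (1 atm), Pd/C, EtOAc–MeOH, 23 °C
Reagents that add atoms: none
Why: Hydrogenolysis should cleave both benzyl ethers and the benzyl ester in one neutral operation, avoiding the Lewis acid and hydroxide that could decarboxylate the beta-resorcylic acid or open the chromone, whose C2–C3 bond is not reduced if the reaction is stopped after three equivalents of hydrogen.

Compound list
1 | orsellinic acid (2,4-dihydroxy-6-methylbenzoic acid) | Cc1cc(O)cc(O)c1C(=O)O | starting material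
2 | benzyl 2,4-bis(benzyloxy)-6-methylbenzoate | Cc1cc(OCc2ccccc2)cc(OCc2ccccc2)c1C(=O)OCc1ccccc1 | intermediate
3 | 2-[3,5-bis(benzyloxy)-2-(benzyloxycarbonyl)phenyl]acetic acid | OC(=O)Cc1cc(OCc2ccccc2)cc(OCc2ccccc2)c1C(=O)OCc1ccccc1 | intermediate
4 | Meldrum's acid (2,2-dimethyl-1,3-dioxane-4,6-dione) | CC1(C)OC(=O)CC(=O)O1 | starting material
5 | benzyl 2,4-bis(benzyloxy)-6-[2-(2,2-dimethyl-4,6-dioxo-1,3-dioxan-5-ylidene)-2-hydroxyethyl]benzoate | CC1(C)OC(=O)C(=C(O)Cc2cc(OCc3ccccc3)cc(OCc3ccccc3)c2C(=O)OCc2ccccc2)C(=O)O1 | intermediate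
6 | octanal | CCCCCCCC=O | starting material
7 | octanal oxime (E/Z mixture) | CCCCCCCC=NO | intermediate
8 | methyl but-3-enoate | C=CCC(=O)OC | starting material
9 | N-hydroxyoctanimidoyl chloride | CCCCCCCC(Cl)=NO | intermediate (not isolated)
10 | octanenitrile oxide | CCCCCCCC#[N+][O-] | intermediate (not isolated)
11 | methyl 2-(3-heptyl-4,5-dihydro-1,2-oxazol-5-yl)acetate (racemic) | CCCCCCCC1=NOC(CC(=O)OC)C1 | intermediate
12 | 3-heptyl-5-(2-methoxyprop-2-en-1-yl)-4,5-dihydro-1,2-oxazole (racemic) | CCCCCCCC1=NOC(CC(=C)OC)C1 | intermediate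
13 | benzyl 2,4-bis(benzyloxy)-6-(2,4-dioxobut-3-en-1-yl)benzoate (acylketene) | O=C=CC(=O)Cc1cc(OCc2ccccc2)cc(OCc2ccccc2)c1C(=O)OCc1ccccc1 | intermediate (not isolated)
14 | benzyl 2,4-bis(benzyloxy)-6-[[6-[(3-heptyl-4,5-dihydro-1,2-oxazol-5-yl)methyl]-6-methoxy-4-oxo-5,6-dihydro-4H-pyran-2-yl]methyl]benzoate (diastereomer mixture) | COC1(CC2CC(CCCCCCC)=NO2)CC(=O)C=C(Cc2cc(OCc3ccccc3)cc(OCc3ccccc3)c2C(=O)OCc2ccccc2)O1 | intermediate (not isolated)
15 | benzyl 2,4-bis(benzyloxy)-6-[[6-[(3-heptyl-4,5-dihydro-1,2-oxazol-5-yl)methyl]-4-oxo-4H-pyran-2-yl]methyl]benzoate (racemic) | CCCCCCCC1=NOC(Cc2cc(=O)cc(Cc3cc(OCc4ccccc4)cc(OCc4ccccc4)c3C(=O)OCc3ccccc3)o2)C1 | intermediate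
16 | benzyl 2,4-bis(benzyloxy)-6-[[6-(2-hydroxy-4-oxoundecyl)-4-oxo-4H-pyran-2-yl]methyl]benzoate (racemic) | CCCCCCCC(=O)CC(O)Cc1cc(=O)cc(Cc2cc(OCc3ccccc3)cc(OCc3ccccc3)c2C(=O)OCc2ccccc2)o1 | intermediate
17 | benzyl 2,4-bis(benzyloxy)-6-[[6-(2,4-dioxoundecyl)-4-oxo-4H-pyran-2-yl]methyl]benzoate | CCCCCCCC(=O)CC(=O)Cc1cc(=O)cc(Cc2cc(OCc3ccccc3)cc(OCc3ccccc3)c2C(=O)OCc2ccccc2)o1 | intermediate (precursor of the key step)
18 | benzyl 2,4-bis(benzyloxy)-6-[(5-heptyl-5-hydroxy-4,7-dioxo-5,6,7,8-tetrahydro-4H-chromen-2-yl)methyl]benzoate (racemic) | CCCCCCCC1(O)CC(=O)Cc2oc(Cc3cc(OCc4ccccc4)cc(OCc4ccccc4)c3C(=O)OCc3ccccc3)cc(=O)c12 | intermediate (not isolated)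
19 | benzyl 2,4-bis(benzyloxy)-6-[(5-heptyl-7-hydroxy-4-oxo-4H-chromen-2-yl)methyl]benzoate | CCCCCCCc1cc(O)cc2oc(Cc3cc(OCc4ccccc4)cc(OCc4ccccc4)c3C(=O)OCc3ccccc3)cc(=O)c12 | intermediate (product of the key step)
20 | siphulin, 2-[(5-heptyl-7-hydroxy-4-oxo-4H-chromen-2-yl)methyl]-4,6-dihydroxybenzoic acid | CCCCCCCc1cc(O)cc2oc(Cc3cc(O)cc(O)c3C(=O)O)cc(=O)c12 | target

Total step count: 11
Longest linear sequence: 8 steps (steps 1, 2, 3, 7, 8, 9, 10, 11; the octanal branch through steps 4, 5, 6 is equally long)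

Steps most likely to fail

1. Step 10. The chain may fold another way. Reversible addition of the C5 enolate oxygen to C8a can transpose the pyrone onto C5–C7–C8a and open a different aldol, or dehydration of the aldol may stall while retro-aldol competes. The fallback builds ring B onto a preformed ring A by a classical chromone synthesis; it sets out from 3 and comes back at 19. Acid 3 is coupled with N,O-dimethylhydroxylamine hydrochloride (EDC, i-Pr2NEt, CH2Cl2) to give Weinreb amide F1. Commercial 5-heptylbenzene-1,3-diol is C-acetylated para to one hydroxyl (AcOH, BF3·OEt2, 80 °C) to give 1-(2-heptyl-4,6-dihydroxyphenyl)ethanone F2. The trilithium salt of F2 (LiN(SiMe3)2, THF, −78 °C → 0 °C) is acylated by F1 in a Claisen-type condensation to give the 1,3-diketone benzyl 2,4-bis(benzyloxy)-6-[4-(2-heptyl-4,6-dihydroxyphenyl)-2,4-dioxobutyl]benzoate F3. Acid-catalysed cyclodehydration (TsOH, toluene, 80 °C) then gives 19.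

2. Step 7. The strongly acidic acyl Meldrum's acid may protonate the enol ether (hydrolysis or double-bond migration) before the acylketene is released, and the acylketene may self-condense. The fallback is a polyanion Claisen route; it sets out from 12 and 3 and comes back at 15. Enol ether 12 is hydrolysed (pyridinium tosylate, wet acetone) to 1-(3-heptyl-4,5-dihydro-1,2-oxazol-5-yl)propan-2-one F4. Its kinetic lithium enolate (LiN(i-Pr)2, THF, −78 °C) is acetylated with N-methoxy-N-methylacetamide to give 1-(3-heptyl-4,5-dihydro-1,2-oxazol-5-yl)pentane-2,4-dione F5. Acid 3 is esterified (TMSCHN2, MeOH–toluene) to benzyl 2,4-bis(benzyloxy)-6-(2-methoxy-2-oxoethyl)benzoate F6. The dianion of F5 (LiN(i-Pr)2, used in excess over F6, −78 °C → 0 °C) is acylated at its terminal methyl by the aliphatic ester of F6 to give benzyl 2,4-bis(benzyloxy)-6-[7-(3-heptyl-4,5-dihydro-1,2-oxazol-5-yl)-2,4,6-trioxoheptyl]benzoate F7. TsOH closes the only possible 4-pyrone and gives 15.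

3. Step 8. The beta-hydroxy ketone may lose water toward conjugation with the pyrone, or cleave by retro-aldol, under the hot reductive conditions. The fallback avoids the hydroxy ketone altogether; it sets out from 15 and comes back at 17, bypassing 16 and step 9. The isoxazoline is dehydrogenated with activated MnO2 (toluene, 90 °C) to benzyl 2,4-bis(benzyloxy)-6-[[6-[(3-heptyl-1,2-oxazol-5-yl)methyl]-4-oxo-4H-pyran-2-yl]methyl]benzoate F8. Reductive N–O cleavage (Mo(CO)6, MeCN–H2O, 80 °C) gives the vinylogous amide benzyl 6-[[6-[(3Z)-4-amino-2-oxoundec-3-en-1-yl]-4-oxo-4H-pyran-2-yl]methyl]-2,4-bis(benzyloxy)benzoate F9, which has no hydroxyl to eliminate. Dilute acid (1 M HCl, THF, 23 °C) hydrolyses it to diketone 17.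

Further compounds
F1 | step 10 | benzyl 2,4-bis(benzyloxy)-6-[2-[methoxy(methyl)amino]-2-oxoethyl]benzoate | CON(C)C(=O)Cc1cc(OCc2ccccc2)cc(OCc2ccccc2)c1C(=O)OCc1ccccc1
F2 | step 10 | 1-(2-heptyl-4,6-dihydroxyphenyl)ethanone | CCCCCCCc1cc(O)cc(O)c1C(C)=O
F3 | step 10 | benzyl 2,4-bis(benzyloxy)-6-[4-(2-heptyl-4,6-dihydroxyphenyl)-2,4-dioxobutyl]benzoate | CCCCCCCc1cc(O)cc(O)c1C(=O)CC(=O)Cc1cc(OCc2ccccc2)cc(OCc2ccccc2)c1C(=O)OCc1ccccc1
F4 | step 7 | 1-(3-heptyl-4,5-dihydro-1,2-oxazol-5-yl)propan-2-one (racemic) | CCCCCCCC1=NOC(CC(C)=O)C1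
F5 | step 7 | 1-(3-heptyl-4,5-dihydro-1,2-oxazol-5-yl)pentane-2,4-dione (racemic) | CCCCCCCC1=NOC(CC(=O)CC(C)=O)C1
F6 | step 7 | benzyl 2,4-bis(benzyloxy)-6-(2-methoxy-2-oxoethyl)benzoate | COC(=O)Cc1cc(OCc2ccccc2)cc(OCc2ccccc2)c1C(=O)OCc1ccccc1
F7 | step 7 | benzyl 2,4-bis(benzyloxy)-6-[7-(3-heptyl-4,5-dihydro-1,2-oxazol-5-yl)-2,4,6-trioxoheptyl]benzoate (racemic) | CCCCCCCC1=NOC(CC(=O)CC(=O)CC(=O)Cc2cc(OCc3ccccc3)cc(OCc3ccccc3)c2C(=O)OCc2ccccc2)C1
F8 | step 8 | benzyl 2,4-bis(benzyloxy)-6-[[6-[(3-heptyl-1,2-oxazol-5-yl)methyl]-4-oxo-4H-pyran-2-yl]methyl]benzoate | CCCCCCCc1cc(Cc2cc(=O)cc(Cc3cc(OCc4ccccc4)cc(OCc4ccccc4)c3C(=O)OCc3ccccc3)o2)on1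
F9 | step 8 | benzyl 6-[[6-[(3Z)-4-amino-2-oxoundec-3-en-1-yl]-4-oxo-4H-pyran-2-yl]methyl]-2,4-bis(benzyloxy)benzoate | CCCCCCC/C(N)=C/C(=O)Cc1cc(=O)cc(Cc2cc(OCc3ccccc3)cc(OCc3ccccc3)c2C(=O)OCc2ccccc2)o1
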